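**Plan** (numbering: ring carbons C1–C10 as in a halimane, C11/C12 chain, butenolide C13 (β-carbon), C14 (=CH), C15 (C=O), C16 (OCH2))

- Retrosynthesis: cut the C1–C5 aldol bond (transannular aldol of a 5,10-seco-dione), rejoin C5 and C10 as the alkene of a Δ5(10)-octalin, open ring A at C4–C5 (epoxide–olefin cyclisation) and at C10–C1 (Negishi), and cut the butenolide at C14–C15 and C13–C16.
- Enabling feature: the butenolide C13=C14(H) unit is a masked terminal alkyne, and O/C16/C15 map onto O1/C2/C5 of an oxazole. A Diels–Alder/retro-Diels–Alder with 4-phenyloxazole (PhCN extruded) makes both ring C–C bonds at once as a 3-furyl group, which is then oxidised regioselectively to the butenolide.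
- Forward order of rings: ring B (cyclohexanone 4) → alkyne 8 → furan 11 → butenolide 16 → ring A by cationic cyclisation (octalin 21) → ten-membered dione 23 → five- and seven-membered rings together by transannular aldol (24).
- Stereochemistry: C8 from ligand-controlled Cu-catalysed conjugate addition; C9 from anti alkylation of the enolate; C3 from Shi epoxidation; C5 and C1 from the reversible transannular aldol (cis-3,5-diol, trans ring fusion by equilibration at C1).

Key step: step 5

Remark: it is assumed that the C1/C5 configuration of the target is that of the thermodynamically preferred aldol adduct of dione 23 (3-OH and 5-OH cis and hydrogen-bonded, C1 epimerisable next to the C10 ketone).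

Step 1
Reactants: 1 2-methylcyclohex-2-en-1-one; 2 allyl iodide
Product: 4 (2S,3R)-2,3-dimethyl-2-(prop-2-en-1-yl)cyclohexan-1-one, via magnesium enolate 3 (not isolated)
Conditions: MeMgBr, CuBr·SMe2 (5 mol %), Josiphos-type diphosphine (6 mol %), t-BuOMe, −78 °C; then 2, DMPU, −78 → 0 °C
Reagents that add atoms: methylmagnesium bromide (C[Mg]Br)
Why: Copper-catalysed asymmetric conjugate addition of the Grignard reagent (ligand antipode chosen so that methyl adds to the face giving the 3R centre, C8) followed by C-allylation of magnesium enolate 3 anti to the new methyl group should set the quaternary C9 with the two methyl groups cis (tandem conjugate addition–enolate alkylation).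

Step 2
Reactants: 4 (2S,3R)-2,3-dimethyl-2-(prop-2-en-1-yl)cyclohexan-1-one
Product: 6 (2S,3R)-2-(3-hydroxypropyl)-2,3-dimethylcyclohexan-1-one, via alkylborane 5 (not isolated)
Conditions: 9-BBN, THF, 0 °C → rt; then NaOH, H2O2, H2O, 0 °C
Reagents that add atoms: hydrogen peroxide (OO)
Why: Anti-Markovnikov hydroboration–oxidation, in which 9-BBN should take the unhindered terminal alkene much faster than the α-quaternary ketone and the stereocentres are untouched.

Step 3
Reactants: 6 (2S,3R)-2-(3-hydroxypropyl)-2,3-dimethylcyclohexan-1-one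
Product: 7 3-[(1S,6R)-1,6-dimethyl-2-oxocyclohexyl]propanal
Conditions: Dess–Martin periodinane, NaHCO3, CH2Cl2, 0 °C → rt
Reagents that add atoms: none
Why: Dess–Martin oxidation should stop at the aldehyde under buffered, non-epimerising conditions and leave the ketone alone.

Step 4
Reactants: 7 3-[(1S,6R)-1,6-dimethyl-2-oxocyclohexyl]propanal
Product: 8 (2S,3R)-2-(but-3-yn-1-yl)-2,3-dimethylcyclohexan-1-one
Conditions: dimethyl (1-diazo-2-oxopropyl)phosphonate, K2CO3, MeOH, 0 °C → rt
Reagents that add atoms: dimethyl (1-diazo-2-oxopropyl)phosphonate (COP(=O)(OC)C(=[N+]=[N-])C(C)=O)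
Why: Seyferth–Gilbert homologation with the Ohira–Bestmann reagent should turn the aldehyde into the terminal alkyne C13≡C14 under mild carbonate conditions that the hindered, non-epimerisable ketone tolerates.

Step 5
Reactants: 8 (2S,3R)-2-(but-3-yn-1-yl)-2,3-dimethylcyclohexan-1-one; 9 4-phenyl-1,3-oxazole
Product: 11 (2S,3R)-2-[2-(furan-3-yl)ethyl]-2,3-dimethylcyclohexan-1-one, via cycloadduct 10 (not isolated)
Conditions: 9 (3 equiv), neat, sealed tube, 220 °C
Reagents that add atoms: none
Why: Thermal [4+2] cycloaddition of the oxazole azadiene (termini C2 and C5) across the terminal alkyne C13≡C14 gives the 7-oxa-2-azabicyclo[2.2.1]heptadiene 10, which undergoes retro-[4+2] with loss of benzonitrile, so that the C14–C15 and C13–C16 bonds are made in one operation. The closest known reaction type is the oxazole–alkyne Diels–Alder/retro-Diels–Alder furan synthesis with 4-phenyloxazole. The furan ring is closed by an intermolecular concerted [4+2] cycloaddition followed by cycloreversion, and no stereocentre is formed. The orientation of the cycloaddition does not matter, because both oxazole termini are CH and both regioisomers of 10 collapse to the same 3-substituted furan; the selectivity that is needed is the direction of the cycloreversion, which the 4-phenyl group secures by making PhC≡N the extruded fragment, helped by the aromaticity gained. Chemoselectivity rests on the substrate: 8 holds only a hindered α-quaternary ketone beside the alkyne, which is why the step is run here, before the enol triflate, the diene and the epoxide exist.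

Step 6
Reactants: 11 (2S,3R)-2-[2-(furan-3-yl)ethyl]-2,3-dimethylcyclohexan-1-one
Product: 13 (5R,6S)-6-[2-(furan-3-yl)ethyl]-5,6-dimethylcyclohex-1-en-1-yl trifluoromethanesulfonate, via potassium enolate 12 (not isolated)
Conditions: KHMDS, THF, −78 °C; then PhNTf2, −78 → 0 °C
Reagents that add atoms: N-phenylbis(trifluoromethanesulfonimide) (O=S(=O)(N(c1ccccc1)S(=O)(=O)C(F)(F)F)C(F)(F)F)
Why: Only C5 carries α-hydrogens (C9 is quaternary), so deprotonation is regiospecific and O-sulfonylation of potassium enolate 12 should give the vinyl triflate (enol triflate formation), the furan being inert to the amide base.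

Step 7
Reactants: 13 (5R,6S)-6-[2-(furan-3-yl)ethyl]-5,6-dimethylcyclohex-1-en-1-yl trifluoromethanesulfonate
Product: 16 (5R,6S)-5,6-dimethyl-6-[2-(5-oxo-2,5-dihydrofuran-3-yl)ethyl]cyclohex-1-en-1-yl trifluoromethanesulfonate, via endoperoxide 14 (not isolated), via hydroxybutenolide 15 (not isolated)
Conditions: O2, hν, rose bengal (cat.), i-Pr2NEt, CH2Cl2, −78 °C; then NaBH4, EtOH, 0 °C; 1 M HCl work-up
Reagents that add atoms: dioxygen (O=O)
Why: [4+2] addition of singlet oxygen to the furan gives endoperoxide 14, the hindered amine removes the proton at the unsubstituted α-carbon remote from the side chain (Kornblum–DeLaMare-type fragmentation) so that this carbon becomes the lactone carbonyl C15 in 15, and borohydride reduction of the masked aldehyde at C16 followed by relactonisation should give the 4-substituted butenolide, the electron-poor vinyl triflate being inert to both reagents.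

Step 8
Reactants: 16 (5R,6S)-5,6-dimethyl-6-[2-(5-oxo-2,5-dihydrofuran-3-yl)ethyl]cyclohex-1-en-1-yl trifluoromethanesulfonate; 17 5-bromo-2-methylpent-2-ene
Product: 19 4-{2-[(1S,6R)-1,6-dimethyl-2-(4-methylpent-3-en-1-yl)cyclohex-2-en-1-yl]ethyl}furan-2(5H)-one, via organozinc bromide 18 (not isolated)
Conditions: 17, Zn, LiCl, THF, 40 °C; then 16, Pd(dppf)Cl2 (5 mol %), THF, 50 °C
Reagents that add atoms: none
Why: Negishi sp3–sp2 cross-coupling of the vinyl triflate with the primary alkylzinc 18 should form the C10–C1 bond, and the mild organozinc tolerates the butenolide that a Grignard reagent would attack.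

Step 9
Reactants: 19 4-{2-[(1S,6R)-1,6-dimethyl-2-(4-methylpent-3-en-1-yl)cyclohex-2-en-1-yl]ethyl}furan-2(5H)-one
Product: 20 4-{2-[(1S,6R)-2-{2-[(2R)-3,3-dimethyloxiran-2-yl]ethyl}-1,6-dimethylcyclohex-2-en-1-yl]ethyl}furan-2(5H)-one
Conditions: D-fructose-derived Shi ketone (0.3 equiv), KHSO5 (Oxone), K2CO3, n-Bu4NHSO4, MeCN/dimethoxymethane/aqueous buffer, 0 °C
Reagents that add atoms: potassium peroxymonosulfate ([K+].[O-]S(=O)(=O)OO)
Why: Shi epoxidation, in which the chiral dioxirane should select the unhindered, electron-rich isopropylidene alkene over the ring alkene shielded by quaternary C9 and over the electron-poor butenolide, and its spiro transition state sets C3 as R.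

Step 10
Reactants: 20 4-{2-[(1S,6R)-2-{2-[(2R)-3,3-dimethyloxiran-2-yl]ethyl}-1,6-dimethylcyclohex-2-en-1-yl]ethyl}furan-2(5H)-one
Product: 21 4-{2-[(1S,2R,6R)-6-hydroxy-1,2,5,5-tetramethyl-1,2,3,4,5,6,7,8-octahydronaphthalen-1-yl]ethyl}furan-2(5H)-one
Conditions: MeAlCl2 (2.2 equiv), CH2Cl2, −78 °C; Et3N/MeOH quench
Reagents that add atoms: none
Why: Lewis-acid opening of the epoxide at tertiary C4 and 6-endo capture by C5 of the cyclohexene through a chair transition state (epoxide-initiated cation–olefin cyclisation) gives the tertiary C10 cation, which should lose H5 to the tetrasubstituted Δ5(10) alkene, while C3 keeps its configuration because only the C4–O bond breaks.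

Step 11
Reactants: 21 4-{2-[(1S,2R,6R)-6-hydroxy-1,2,5,5-tetramethyl-1,2,3,4,5,6,7,8-octahydronaphthalen-1-yl]ethyl}furan-2(5H)-one
Product: 23 4-{2-[(1S,2R,7R)-7-hydroxy-1,2,6,6-tetramethyl-5,10-dioxocyclodecyl]ethyl}furan-2(5H)-one, via ozonide 22 (not isolated)
Conditions: O3, CH2Cl2, −78 °C (Sudan Red 7B end point); then PPh3, −78 °C → rt
Reagents that add atoms: ozone ([O-][O+]=O)
Why: Ozonolysis, in which electrophilic ozone should cleave the electron-rich tetrasubstituted alkene far faster than the conjugated butenolide alkene when dosed to an indicator end point, and reduction of ozonide 22 gives the cyclodecane-1,6-dione.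

Step 12
Reactants: 23 4-{2-[(1S,2R,7R)-7-hydroxy-1,2,6,6-tetramethyl-5,10-dioxocyclodecyl]ethyl}furan-2(5H)-one
Product: 24 4-{2-[(2R,3aS,5S,6R,8aS)-2,8a-dihydroxy-1,1,5,6-tetramethyl-4-oxodecahydroazulen-5-yl]ethyl}furan-2(5H)-one
Conditions: DBU (0.2 equiv), CH2Cl2, 0 °C → rt
Reagents that add atoms: none
Why: Reversible transannular aldol addition of the C10 enolate (through C1, C9 being quaternary) to the C5 ketone, the carbonyl activated by the hydrogen bond from 3-OH, closes the five-membered ring through a 5-(enolexo)-exo-trig transition state and leaves the seven-membered ring, and under equilibrating conditions C5 should settle with 5-OH cis to 3-OH (hydrogen-bonded 1,3-diol) and C1, epimerisable next to C10=O, in the trans-fused arrangement of the target.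

**Compound list**

1 | 2-methylcyclohex-2-en-1-one | CC1=CCCCC1=O | starting material
2 | allyl iodide (3-iodoprop-1-ene) | C=CCI | starting material
3 | bromomagnesium (3R)-2,3-dimethylcyclohex-1-en-1-olate | C[C@@H]1CCCC(O[Mg]Br)=C1C | intermediate
4 | (2S,3R)-2,3-dimethyl-2-(prop-2-en-1-yl)cyclohexan-1-one | C[C@@H]1CCCC(=O)[C@@]1(C)CC=C | intermediate
5 | (2S,3R)-2-[3-(9-borabicyclo[3.3.1]nonan-9-yl)propyl]-2,3-dimethylcyclohexan-1-one | C[C@@H]1CCCC(=O)[C@@]1(C)CCCB1C2CCCC1CCC2 | intermediate
6 | (2S,3R)-2-(3-hydroxypropyl)-2,3-dimethylcyclohexan-1-one | C[C@@H]1CCCC(=O)[C@@]1(C)CCCO | intermediate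
7 | 3-[(1S,6R)-1,6-dimethyl-2-oxocyclohexyl]propanal | C[C@@H]1CCCC(=O)[C@@]1(C)CCC=O | intermediate
8 | (2S,3R)-2-(but-3-yn-1-yl)-2,3-dimethylcyclohexan-1-one | C[C@@H]1CCCC(=O)[C@@]1(C)CCC#C | intermediate
9 | 4-phenyl-1,3-oxazole | c1ccc(cc1)-c1cocn1 | starting material
10 | (2S,3R)-2,3-dimethyl-2-[2-(3-phenyl-7-oxa-2-azabicyclo[2.2.1]hepta-2,5-dien-6-yl)ethyl]cyclohexan-1-one (one of two regioisomers, both give 11; bridgehead configuration not fixed) | C[C@@H]1CCCC(=O)[C@@]1(C)CCC1=CC2OC1N=C2c1ccccc1 | intermediate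
11 | (2S,3R)-2-[2-(furan-3-yl)ethyl]-2,3-dimethylcyclohexan-1-one | C[C@@H]1CCCC(=O)[C@@]1(C)CCc1ccoc1 | intermediate
12 | potassium (5R,6S)-6-[2-(furan-3-yl)ethyl]-5,6-dimethylcyclohex-1-en-1-olate | C[C@@H]1CCC=C([O-])[C@@]1(C)CCc1ccoc1.[K+] | intermediate
13 | (5R,6S)-6-[2-(furan-3-yl)ethyl]-5,6-dimethylcyclohex-1-en-1-yl trifluoromethanesulfonate | C[C@@H]1CCC=C(OS(=O)(=O)C(F)(F)F)[C@@]1(C)CCc1ccoc1 | intermediate
14 | (5R,6S)-5,6-dimethyl-6-[2-(2,3,7-trioxabicyclo[2.2.1]hept-5-en-5-yl)ethyl]cyclohex-1-en-1-yl trifluoromethanesulfonate (bridgehead configuration not fixed) | C[C@@H]1CCC=C(OS(=O)(=O)C(F)(F)F)[C@@]1(C)CCC1=CC2OOC1O2 | intermediate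
15 | (5R,6S)-6-[2-(2-hydroxy-5-oxo-2,5-dihydrofuran-3-yl)ethyl]-5,6-dimethylcyclohex-1-en-1-yl trifluoromethanesulfonate (hemiacetal epimers) | C[C@@H]1CCC=C(OS(=O)(=O)C(F)(F)F)[C@@]1(C)CCC1=CC(=O)OC1O | intermediate
16 | (5R,6S)-5,6-dimethyl-6-[2-(5-oxo-2,5-dihydrofuran-3-yl)ethyl]cyclohex-1-en-1-yl trifluoromethanesulfonate | C[C@@H]1CCC=C(OS(=O)(=O)C(F)(F)F)[C@@]1(C)CCC1=CC(=O)OC1 | intermediate
17 | 5-bromo-2-methylpent-2-ene | CC(C)=CCCBr | starting material
18 | (4-methylpent-3-en-1-yl)zinc bromide | CC(C)=CCC[Zn]Br | intermediate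
19 | 4-{2-[(1S,6R)-1,6-dimethyl-2-(4-methylpent-3-en-1-yl)cyclohex-2-en-1-yl]ethyl}furan-2(5H)-one | C[C@@H]1CCC=C(CCC=C(C)C)[C@@]1(C)CCC1=CC(=O)OC1 | intermediate
20 | 4-{2-[(1S,6R)-2-{2-[(2R)-3,3-dimethyloxiran-2-yl]ethyl}-1,6-dimethylcyclohex-2-en-1-yl]ethyl}furan-2(5H)-one | C[C@@H]1CCC=C(CC[C@H]2OC2(C)C)[C@@]1(C)CCC1=CC(=O)OC1 | intermediate
21 | 4-{2-[(1S,2R,6R)-6-hydroxy-1,2,5,5-tetramethyl-1,2,3,4,5,6,7,8-octahydronaphthalen-1-yl]ethyl}furan-2(5H)-one | C[C@@H]1CCC2=C(CC[C@@H](O)C2(C)C)[C@@]1(C)CCC1=CC(=O)OC1 | intermediate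
22 | secondary ozonide of 21 (1,2,4-trioxolane spanning the former alkene carbons C5 and C10; configuration at these two carbons not fixed) | C[C@@H]1CCC24OOC(O2)(CC[C@@H](O)C4(C)C)[C@@]1(C)CCC1=CC(=O)OC1 | intermediate
23 | 4-{2-[(1S,2R,7R)-7-hydroxy-1,2,6,6-tetramethyl-5,10-dioxocyclodecyl]ethyl}furan-2(5H)-one | C[C@@H]1CCC(=O)C(C)(C)[C@H](O)CCC(=O)[C@@]1(C)CCC1=CC(=O)OC1 | intermediate
24 | 4-{2-[(2R,3aS,5S,6R,8aS)-2,8a-dihydroxy-1,1,5,6-tetramethyl-4-oxodecahydroazulen-5-yl]ethyl}furan-2(5H)-one | C[C@@H]1CC[C@]2(O)[C@H](C[C@@H](O)C2(C)C)C(=O)[C@@]1(C)CCC1=CC(=O)OC1 | target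

**Step count and risks**

Total step count: 12. Longest linear sequence: 12 steps (from 1).

Steps most likely to fail:

1. Step 12. The ten-membered dione is nearly symmetric in its reactivity, so the transannular aldol may run the other way (C6 onto C10), the C5/C1 configuration may equilibrate to another diastereomer, or the aldol may dehydrate. Fallback, setting out from 21: Dess–Martin oxidation of 3-OH should give the octalin-3-one F1, and ozonolysis (O3; PPh3) the 3,5,10-triketone F2. In F2 the C5 carbonyl belongs to a non-enolisable 2,2-dimethyl-1,3-dione and is the most electrophilic in the ring, so DBU should give the C1–C5 aldol as the 3-oxo aldol F3. Chelation-controlled reduction (Et2BOMe, NaBH4, THF/MeOH, −78 °C; Narasaka–Prasad) should then deliver hydride to the face opposite the boron chelate of 5-OH and give the cis-3,5-diol, sparing the hindered C10 ketone. The fallback comes back to the route at 24.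

2. Step 10. The C10 cation may lose the proton from C1 instead of C5 (wrong alkene position), or a methyl group may shift from C9 to C10 before elimination. Fallback, setting out from 20: radical instead of cationic cyclisation. Cp2TiCl (from Cp2TiCl2 and Mn, 2,4,6-collidine hydrochloride, THF) opens the epoxide homolytically to the tertiary C4 radical; 6-endo cyclisation and β-hydride elimination from the alkyltitanium should give mainly the Δ1(10)-octalinol F4 without skeletal rearrangement. Hydrogen-atom-transfer isomerisation (Co(salen)Cl cat., PhSiH3, benzene, rt) should then move the alkene to the tetrasubstituted position. The fallback comes back at 21.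

3. Step 5. The unactivated alkyne may add too slowly at 220 °C, and the ketone enol may close thermally onto the alkyne (ene-type reaction) or the material may decompose. Fallback, setting out from 8: a ketene route at room temperature that forms the same two bonds. Dichloroketene (Cl3CCOCl, Zn(Cu), Et2O/DME) should add to the alkyne with the carbonyl carbon on C14 to give the 4,4-dichlorocyclobutenone F5; Zn, AcOH, TMEDA should give the cyclobutenone F6; Baeyer–Villiger ring expansion (mCPBA, NaHCO3, CH2Cl2, 0 °C) with migration of the ring CH2, driven by release of four-ring strain, should give the keto butenolide F7. Tf2O with 2,6-di-tert-butyl-4-methylpyridine in CH2Cl2 then forms the enol triflate without an amide base. The fallback comes back at 16.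

**Further compounds**

F1 | step 12 | 4-{2-[(1S,2R)-1,2,5,5-tetramethyl-6-oxo-1,2,3,4,5,6,7,8-octahydronaphthalen-1-yl]ethyl}furan-2(5H)-one | C[C@@H]1CCC2=C(CCC(=O)C2(C)C)[C@@]1(C)CCC1=CC(=O)OC1
F2 | step 12 | 4-{2-[(1S,2R)-1,2,6,6-tetramethyl-5,7,10-trioxocyclodecyl]ethyl}furan-2(5H)-one | C[C@@H]1CCC(=O)C(C)(C)C(=O)CCC(=O)[C@@]1(C)CCC1=CC(=O)OC1
F3 | step 12 | 4-{2-[(3aS,5S,6R,8aS)-8a-hydroxy-1,1,5,6-tetramethyl-2,4-dioxodecahydroazulen-5-yl]ethyl}furan-2(5H)-one | C[C@@H]1CC[C@]2(O)[C@H](CC(=O)C2(C)C)C(=O)[C@@]1(C)CCC1=CC(=O)OC1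
F4 | step 10 | 4-{2-[(1S,2R,6R)-6-hydroxy-1,2,5,5-tetramethyl-1,2,3,4,4a,5,6,7-octahydronaphthalen-1-yl]ethyl}furan-2(5H)-one (configuration at C4a not fixed) | C[C@@H]1CCC2C(=CC[C@@H](O)C2(C)C)[C@@]1(C)CCC1=CC(=O)OC1
F5 | step 5 | 4,4-dichloro-3-{2-[(1S,6R)-1,6-dimethyl-2-oxocyclohexyl]ethyl}cyclobut-2-en-1-one | C[C@@H]1CCCC(=O)[C@@]1(C)CCC1=CC(=O)C1(Cl)Cl
F6 | step 5 | 3-{2-[(1S,6R)-1,6-dimethyl-2-oxocyclohexyl]ethyl}cyclobut-2-en-1-one | C[C@@H]1CCCC(=O)[C@@]1(C)CCC1=CC(=O)C1
F7 | step 5 | 4-{2-[(1S,6R)-1,6-dimethyl-2-oxocyclohexyl]ethyl}furan-2(5H)-one | C[C@@H]1CCCC(=O)[C@@]1(C)CCC1=CC(=O)OC1
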